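**Retrosynthetic overview**
- The target is an 8-O-4′ neolignan with (7R,8R)-threo configuration. The last bond cut is ring B C4′–C7′ (aryl–alkenyl), made by Suzuki–Miyaura coupling of a ring B aryl bromide with an (E)-3-hydroxypropenyl boronate.
- The key cut is ring A C1–C7. The strategy rests on the benzylic carbinol C7 sitting next to C8, which carries the C9 methyl and the ring B ether oxygen flanked by two ortho methoxy groups. That oxygen and the C7 carbonyl oxygen can hold magnesium in a five-membered chelate, so C8 can direct the addition of a ring A arylmagnesium to C7.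
- The (R)-2-aryloxypropanal comes from ethyl (S)-lactate: Mitsunobu etherification with the ring B bromophenol (inversion gives 8R), then half-reduction of the ester.
- No ring is formed; rings A and B are both bought as bromoarenes.

Key step: step 4

Assumption: neolignan numbering is used (ring A = 3,4,5-trimethoxyphenyl, C7 = carbinol carbon, C8 = ether-bearing carbon, C9 = methyl, ring B = the 2,6-dimethoxyphenoxy ring), and the THF that enters with the Grignard solution is taken not to break the magnesium chelate while CH2Cl2 is the bulk solvent.

**Step 1**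
Reactants: 1 ethyl (S)-lactate; 2 4-bromo-2,6-dimethoxyphenol
Product: 3 ethyl (R)-2-(4-bromo-2,6-dimethoxyphenoxy)propanoate
Conditions: PPh3 (1.3 equiv), DIAD (1.3 equiv), THF, 0 °C to rt
Reagents that add atoms: none
Why: Mitsunobu etherification, in which the phenoxide displaces the oxyphosphonium group at the ester-activated lactate carbon by SN2 with inversion, so the S alcohol should give the R aryl ether that becomes C8.

**Step 2**
Reactants: 3 ethyl (R)-2-(4-bromo-2,6-dimethoxyphenoxy)propanoate
Product: 5 (R)-2-(4-bromo-2,6-dimethoxyphenoxy)propanal, via aluminium hemiacetal 4 (not isolated)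
Conditions: i-Bu2AlH (1.1 equiv), CH2Cl2, −78 °C; then aq. potassium sodium tartrate (KNaC4H4O6); crude aldehyde dried (Na2SO4, toluene azeotrope) and used at once
Reagents that add atoms: none
Why: Partial reduction of an ester with i-Bu2AlH, where the tetrahedral aluminium hemiacetal is held at −78 °C by the neighbouring aryloxy oxygen and should release the aldehyde only on work-up, leaving C8 and the aryl bromide untouched.

**Step 3**
Reactants: 6 5-bromo-1,2,3-trimethoxybenzene
Product: 7 3,4,5-trimethoxyphenylmagnesium bromide
Conditions: Mg turnings (1.2 equiv), I2 (cat.), THF (to about 1 M), 40–60 °C; solution titrated and used directly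
Reagents that add atoms: magnesium, [Mg]
Why: Grignard reagent formation by insertion of magnesium metal into an unhindered aryl C–Br bond, which the methoxy groups tolerate.

**Step 4**
Reactants: 5 (R)-2-(4-bromo-2,6-dimethoxyphenoxy)propanal; 7 3,4,5-trimethoxyphenylmagnesium bromide
Product: 10 (1R,2R)-2-(4-bromo-2,6-dimethoxyphenoxy)-1-(3,4,5-trimethoxyphenyl)propan-1-ol, via magnesium bromide chelate 8 (not isolated), via bromomagnesium alkoxide 9 (not isolated)
Conditions: 5, MgBr2·OEt2 (3 equiv), CH2Cl2, −40 to −78 °C, 30 min; then 7 (1.5 equiv, slow addition), −78 °C; then aq. NH4Cl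
Reagents that add atoms: none
Why: This is a Cram-chelate 1,2-addition of an aryl Grignard reagent to an α-alkoxy aldehyde, in which MgBr2 first ties the C7 carbonyl oxygen and the C8 ether oxygen into a five-membered chelate (supported by an ortho methoxy oxygen of ring B), fixing the C7–C8 rotamer and making the chelated carbonyl the most electrophilic species present. The aryl group of 7 should then reach C7 from the chelate face that carries the C8 hydrogen, away from the C9 methyl, which is the Re face of the (R)-aldehyde and gives the 7R carbinol, the threo (7R,8R) relation, with C8 as the controlling element carried through unchanged. One C–C bond (ring A C1–C7) and one stereocentre are formed, and no ring is closed. The selectivity needed is chelate attack over Felkin–Anh attack (which would give the erythro epimer), and it is secured by precomplexation with excess MgBr2·OEt2 in CH2Cl2 at −78 °C, by keeping the THF of the reagent a minor component, and by the faster reaction of the chelated carbonyl. The ring B aryl bromide should survive because bromine–magnesium exchange with an aryl Grignard reagent is negligible at −78 °C, and the weakly basic aryl nucleophile should add faster than it enolises C8–H.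

**Step 5**
Reactants: 10 (1R,2R)-2-(4-bromo-2,6-dimethoxyphenoxy)-1-(3,4,5-trimethoxyphenyl)propan-1-ol; 11 (E)-3-hydroxyprop-1-enylboronic acid pinacol ester
Product: 12 (1R,2R)-2-{4-[(E)-3-hydroxyprop-1-enyl]-2,6-dimethoxyphenoxy}-1-(3,4,5-trimethoxyphenyl)propan-1-ol
Conditions: Pd(dppf)Cl2·CH2Cl2 (5 mol %), K2CO3 (3 equiv), 11 (1.5 equiv), 1,4-dioxane/H2O (4:1), argon, 80 °C
Reagents that add atoms: none
Why: Suzuki–Miyaura coupling of an aryl bromide with no ortho substituents and an alkenyl boronate, which proceeds with retention of the E geometry and should tolerate both free hydroxyl groups and leave C7 and C8 untouched.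

**Compound list**
1 | ethyl (S)-lactate | CCOC(=O)[C@H](C)O | starting material
2 | 4-bromo-2,6-dimethoxyphenol | COc1cc(Br)cc(OC)c1O | starting material
3 | ethyl (R)-2-(4-bromo-2,6-dimethoxyphenoxy)propanoate | CCOC(=O)[C@@H](C)Oc1c(OC)cc(Br)cc1OC | intermediate
4 | diisobutylaluminium hemiacetal of ester 3, [(2R)-2-(4-bromo-2,6-dimethoxyphenoxy)-1-ethoxypropoxy]diisobutylaluminium, epimer mixture at the hemiacetal carbon (formed in the flask, not isolated) | CCOC(O[Al](CC(C)C)CC(C)C)[C@@H](C)Oc1c(OC)cc(Br)cc1OC | intermediate
5 | (R)-2-(4-bromo-2,6-dimethoxyphenoxy)propanal | O=C[C@@H](C)Oc1c(OC)cc(Br)cc1OC | intermediate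
6 | 5-bromo-1,2,3-trimethoxybenzene | COc1cc(Br)cc(OC)c1OC | starting material
7 | 3,4,5-trimethoxyphenylmagnesium bromide | COc1cc([Mg]Br)cc(OC)c1OC | intermediate
8 | magnesium bromide chelate of aldehyde 5, written as the 1:1 adduct (formed in the flask, not isolated) | O=C[C@@H](C)Oc1c(OC)cc(Br)cc1OC.Br[Mg]Br | intermediate
9 | bromomagnesium alkoxide of alcohol 10 (formed in the flask, not isolated) | COc1cc([C@@H](O[Mg]Br)[C@@H](C)Oc2c(OC)cc(Br)cc2OC)cc(OC)c1OC | intermediate
10 | (1R,2R)-2-(4-bromo-2,6-dimethoxyphenoxy)-1-(3,4,5-trimethoxyphenyl)propan-1-ol | COc1cc([C@@H](O)[C@@H](C)Oc2c(OC)cc(Br)cc2OC)cc(OC)c1OC | intermediate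
11 | (E)-3-hydroxyprop-1-enylboronic acid pinacol ester | OC/C=C/B1OC(C)(C)C(C)(C)O1 | starting material
12 | (1R,2R)-2-{4-[(E)-3-hydroxyprop-1-enyl]-2,6-dimethoxyphenoxy}-1-(3,4,5-trimethoxyphenyl)propan-1-ol | COc1cc([C@@H](O)[C@@H](C)Oc2c(OC)cc(/C=C/CO)cc2OC)cc(OC)c1OC | target

**Step count and risks**
Total step count: 5. Longest linear sequence: 4 steps (steps 1, 2, 4, 5 from ethyl (S)-lactate); step 3 is a one-step side branch.

Steps most likely to fail:

1. Step 4. The aryloxy oxygen is a weak donor and THF competes for magnesium, so the chelate may not form fully and open Felkin–Anh attack would erode the facial selectivity at C7. Enolisation could also erode C8. The fallback sets out from aldehyde 5 and moves the stereocontrol from the C–C bond formation to a ketone reduction. Addition of 7 in THF without Lewis acid would give 10 mixed with its C7 epimer (1S,2R)-2-(4-bromo-2,6-dimethoxyphenoxy)-1-(3,4,5-trimethoxyphenyl)propan-1-ol F1. The mixture would be oxidised with Dess–Martin periodinane (NaHCO3, CH2Cl2, 0 °C) to (R)-2-(4-bromo-2,6-dimethoxyphenoxy)-1-(3,4,5-trimethoxyphenyl)propan-1-one F2. Reduction with the bulky, non-chelating LiBH(s-Bu)3 in THF at −78 °C should follow the Felkin–Anh course, with the aryloxy group anti to the incoming hydride. Because hydride is now the entering group in place of aryl, that course should give the threo alcohol, and the route is rejoined at 10.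

2. Step 2. Over-reduction to the primary alcohol, or loss of configuration at C8 of the α-aryloxy aldehyde during the aluminium work-up, would waste the material entering the key step. The fallback sets out from ester 3. Full reduction with LiBH4 (THF, 0 °C to rt) would give (R)-2-(4-bromo-2,6-dimethoxyphenoxy)propan-1-ol F3, a configurationally stable compound that can be purified and stored. Oxidation with Dess–Martin periodinane (NaHCO3, CH2Cl2, 0 °C) under non-basic conditions would give the aldehyde just before use, and the route is rejoined at 5.

3. Step 5. Protodeboronation of the unprotected hydroxyalkenyl boronate, slow oxidative addition of zerovalent palladium to the electron-rich aryl bromide, or palladium-mediated oxidation of the benzylic alcohol could stall the coupling. The fallback sets out from bromide 10 and builds the side chain in two steps by a different bond-forming mode. A Mizoroki–Heck reaction with methyl acrylate (Pd(OAc)2, P(o-tol)3, NaOAc, DMF, 110 °C) should give methyl (E)-3-{4-[(1R,2R)-1-hydroxy-1-(3,4,5-trimethoxyphenyl)propan-2-yl]oxy-3,5-dimethoxyphenyl}prop-2-enoate F4. Reduction of the ester with i-Bu2AlH (4 equiv, CH2Cl2, −78 °C) should then give the allylic alcohol, and the route is rejoined at target 12.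

**Further compounds**
F1 | step 4 | (1S,2R)-2-(4-bromo-2,6-dimethoxyphenoxy)-1-(3,4,5-trimethoxyphenyl)propan-1-ol | COc1cc([C@H](O)[C@@H](C)Oc2c(OC)cc(Br)cc2OC)cc(OC)c1OC
F2 | step 4 | (R)-2-(4-bromo-2,6-dimethoxyphenoxy)-1-(3,4,5-trimethoxyphenyl)propan-1-one | COc1cc(C(=O)[C@@H](C)Oc2c(OC)cc(Br)cc2OC)cc(OC)c1OC
F3 | step 2 | (R)-2-(4-bromo-2,6-dimethoxyphenoxy)propan-1-ol | OC[C@@H](C)Oc1c(OC)cc(Br)cc1OC
F4 | step 5 | methyl (E)-3-{4-[(1R,2R)-1-hydroxy-1-(3,4,5-trimethoxyphenyl)propan-2-yl]oxy-3,5-dimethoxyphenyl}prop-2-enoate | COc1cc([C@@H](O)[C@@H](C)Oc2c(OC)cc(/C=C/C(=O)OC)cc2OC)cc(OC)c1OC
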